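I had to say whether epsilon or delta ends with more target per substrate charged.

| flask | substrate | reagent in the second phase | remark | time | volume of the second phase over the first |
|---|---|---|---|---|---|
| autumn | 0.10 M | 0.28 M | run made earlier |  |  |
| summer | 0.10 M | 0.55 M | run made earlier |  |  |
| spring | 0.13 M | 0.20 M | run made earlier |  |  |
| epsilon | 0.20 M | 0.400 M |  | 1.2 d | 0.50 |
| delta | 0.10 M | 0.200 M |  | 2.5 d | 0.50 |

- autumn (time / d: target / %, substrate / %): 0.500: 31.4, 2.8; 1.04: 32.2, 0; 1.67: 31.7, 0; 2.08: 31.6, 0.6; 2.50: 31.5, 1.1
- summer (time / d: target / %, substrate / %): 0.500: 48.8, 0; 1.04: 48.9, 1.0; 1.67: 49.1, 0.9; 2.08: 49.4, 0.9; 2.50: 49.8, 0.3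
- spring (time / d: target / %, substrate / %): 0.208: 18.0, 35.5; 0.417: 17.7, 11.8; 0.625: 17.0, 4.4; 1.25: 17.9, 0.5; 2.50: 17.7, 0.3

(readings scatter by 0.5 percentage points)

1. which of the two ends with the higher amount of target, in percent of the substrate charged ("neither" if they lie within 2 percentage points) (epsilon / delta / neither)
2. target at the end, in percent of the substrate charged, epsilon
3. target at the end, in percent of the substrate charged, delta

- in the second phase: reagent in the second phase; everything else is in the first
- charges count per volume of the first phase; a concentration in a rate is the amount of a species over the volume of its own phase; every rate counts per litre of the first phase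
- the earlier runs hold the two phases in the same ratio of volumes as the flask asked about

The spring run looked contradictory. At 0.208 d target read 18.0 % with 35.5 % of the substrate still there, and at 2.50 d it read 17.7 % with 0.3 % left. A third of the charge had gone, yet target stayed level within its scatter.

I followed one substrate molecule and supposed a fork: it meets reagent and makes target, or it meets target and destroys that too. The odds are reagent against target, so target climbs until gain equals loss and then stands while substrate keeps going, a quasi-steady state. Target at balance then goes with reagent, so I read from spring the balance constant, target at balance per reagent charged: 0.115. Times reagent over substrate, it gives a flask's balance fraction. For autumn that is 32.2 % against 31.5 % read. For summer it is 63.3 % against 49.8 %, so I trusted it well under the full charge.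

Epsilon has twice delta's substrate and twice its reagent, so the fractions came to 23.0 % and 23.0 %. Spring's substrate time constant, 0.190 d, is shorter than either flask's time, so I expected a tie.

The forecast said neither, with 22.7 % for epsilon and 22 % for delta, slightly below my figures, on this ground: “So target formation stops because reagent runs out, and the remaining substrate goes to waste.”

The answer was neither: epsilon ended at 23.2 % and delta at 23.3 %, as the balance fraction of 23.0 % said.

    reagent in the reaction phase ⇌ reagent in the second phase, rate k1*([reagent in the reaction phase] - [reagent in the second phase]/K1) per volume of the first phase (partition coefficient = 0.870, kL = 2.80 /h)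
    substrate + reagent in the reaction phase → target (k = 1.10 /M/h)
    substrate + target → side product (k = 4.60 /M/h)

The main reason is the loss of target to substrate: without that step delta ends at 99.5 %, not 23.3 %. Delta's second phase still held 21.0 % of its reagent charge, with substrate at 0 %, so substrate was the limiting reagent. For a neighbour of epsilon with 0.12 M of substrate, the balance fraction gives 38.4 %; the computed result is 36.1 %.

The numbers in the tables are calculated with made-up constants.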